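**Plan**

1. The target is the achiral flavonol 3,5,8,3',5'-pentahydroxy-7,4'-dimethoxyflavone. Removing four O-benzyl groups and the C3 hydroxyl in the retrosynthetic sense leads back to a tetrabenzylated flavone.
2. Enabling feature: in pyranone ring C the carbonyl carbon C4 carries no substituent. It is bonded only to C4a of ring A and to C3, and O1 links C8a to C2, so C4 can be one molecule of CO.
3. Cutting C4–C4a, C3–C4 and O1–C2 together gives three pieces: a ring A 2-iodophenol (I on C4a, OH on C8a), carbon monoxide, and a ring B arylacetylene whose alkyne carbons are C2 and C3.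
4. Rings A and B are bought as benzenes and prepared separately. Ring A comes from 3,4-dihydroxy-5-methoxybenzaldehyde (iodination ortho to the free OH marks C4a, and Baeyer–Villiger oxidation turns CHO into the C5 oxygen). Ring B comes from 3,5-dihydroxy-4-methoxybenzoic acid (ester, aldehyde, alkyne).
5. Ring C is the only ring built, in one palladium-catalysed three-component step. C3 oxidation and hydrogenolysis then finish the synthesis.
6. Stereochemistry: the target has no stereocentre and no stereogenic double bond, so nothing has to be controlled.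

Key step: step 11

Remark: flavone numbering (O1, C2, C3, C4, C4a, C5 to C8, C8a; ring B primed) is used for the atoms that end up in the target. The transient epoxide of step 12 is racemic and is drawn as one enantiomer.

**Step 1**
Reactants: 1 3,4-dihydroxy-5-methoxybenzaldehyde
Product: 2 4-(benzyloxy)-3-hydroxy-5-methoxybenzaldehyde
Conditions: BnBr (1.0 equiv), NaHCO3, DMF, 40 °C
Reagents that add atoms: benzyl bromide, BrCc1ccccc1
Why: The 4-OH is para to the formyl group and is the more acidic catechol hydroxyl, so a weak base ionises only this one and the Williamson etherification with one equivalent of halide occurs there, as is usual for 3,4-dihydroxybenzaldehydes.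

**Step 2**
Reactants: 2 4-(benzyloxy)-3-hydroxy-5-methoxybenzaldehyde
Product: 3 4-(benzyloxy)-3-hydroxy-2-iodo-5-methoxybenzaldehyde
Conditions: ICl (1.05 equiv), pyridine, 1,4-dioxane, 0 °C to rt
Reagents that add atoms: iodine monochloride, ClI
Why: Electrophilic aromatic iodination of 3-hydroxy-4-alkoxybenzaldehydes with ICl–pyridine goes ortho to the free hydroxyl at C2 (the isovanillin pattern), and here C2 is also para to the 5-methoxy group while C6 is screened by the methyl of that group.

**Step 3**
Reactants: 3 4-(benzyloxy)-3-hydroxy-2-iodo-5-methoxybenzaldehyde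
Product: 4 4-(benzyloxy)-2-iodo-5-methoxy-3-(methoxymethoxy)benzaldehyde
Conditions: MOMCl, iPr2NEt, CH2Cl2, 0 °C to rt
Reagents that add atoms: chloromethyl methyl ether, COCCl
Why: O-alkylation of the phenol to its MOM acetal masks the future C8a hydroxyl with a small group that withstands peracid, carbonate and benzylation and is orthogonal to benzyl.

**Step 4**
Reactants: 4 4-(benzyloxy)-2-iodo-5-methoxy-3-(methoxymethoxy)benzaldehyde
Product: 6 4-(benzyloxy)-2-iodo-5-methoxy-3-(methoxymethoxy)phenol, via aryl formate 5 (not isolated)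
Conditions: mCPBA, CH2Cl2, rt; aq. Na2S2O3 wash; then K2CO3 (cat.), MeOH, rt
Reagents that add atoms: 3-chloroperoxybenzoic acid, O=C(OO)c1cccc(Cl)c1
Why: Baeyer–Villiger oxidation of this trialkoxybenzaldehyde should proceed with aryl migration (helped by the para-alkoxy and ortho-iodo groups) to the formate, which carbonate-catalysed methanolysis cleaves, and the thiosulfate wash returns any trivalent iodine species to the aryl iodide.

**Step 5**
Reactants: 6 4-(benzyloxy)-2-iodo-5-methoxy-3-(methoxymethoxy)phenol
Product: 7 1,4-bis(benzyloxy)-2-iodo-5-methoxy-3-(methoxymethoxy)benzene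
Conditions: BnBr, K2CO3, DMF, rt to 50 °C
Reagents that add atoms: benzyl bromide, BrCc1ccccc1
Why: Williamson etherification of the only free phenol puts the benzyl group on the future C5 oxygen, and the aryl iodide and the MOM acetal are inert to carbonate.

**Step 6**
Reactants: 7 1,4-bis(benzyloxy)-2-iodo-5-methoxy-3-(methoxymethoxy)benzene
Product: 8 3,6-bis(benzyloxy)-2-iodo-5-methoxyphenol
Conditions: conc. HCl (cat.), MeOH–THF, 40 °C
Reagents that add atoms: none
Why: Acid-catalysed acetal exchange with methanol removes the phenolic MOM group under conditions mild enough to spare the benzyl ethers and to avoid protodeiodination of the electron-rich iodide.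

**Step 7**
Reactants: 9 3,5-dihydroxy-4-methoxybenzoic acid
Product: 10 benzyl 3,5-bis(benzyloxy)-4-methoxybenzoate
Conditions: BnBr (3.3 equiv), K2CO3, DMF, 60 °C
Reagents that add atoms: benzyl bromide, BrCc1ccccc1
Why: Exhaustive O-alkylation of both phenols and the carboxylate in one operation is routine for gallic acid derivatives.

**Step 8**
Reactants: 10 benzyl 3,5-bis(benzyloxy)-4-methoxybenzoate
Product: 11 [3,5-bis(benzyloxy)-4-methoxyphenyl]methanol
Conditions: LiAlH4, THF, 0 °C to rt
Reagents that add atoms: none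
Why: Hydride reduction of the ester gives the primary benzylic alcohol and leaves aryl benzyl and methyl ethers untouched.

**Step 9**
Reactants: 11 [3,5-bis(benzyloxy)-4-methoxyphenyl]methanol
Product: 12 3,5-bis(benzyloxy)-4-methoxybenzaldehyde
Conditions: MnO2 (activated), CH2Cl2, rt
Reagents that add atoms: none
Why: Activated MnO2 oxidises benzylic alcohols selectively to aldehydes without over-oxidation.

**Step 10**
Reactants: 12 3,5-bis(benzyloxy)-4-methoxybenzaldehyde; 13 dimethyl (1-diazo-2-oxopropyl)phosphonate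
Product: 14 1,3-bis(benzyloxy)-5-ethynyl-2-methoxybenzene
Conditions: K2CO3, MeOH–THF, rt
Reagents that add atoms: dimethyl (1-diazo-2-oxopropyl)phosphonate 13, CC(=O)C(=[N+]=[N-])P(=O)(OC)OC
Why: The Ohira–Bestmann variant of the Seyferth–Gilbert homologation converts non-enolisable aromatic aldehydes into terminal alkynes under mild carbonate conditions.

**Step 11**
Reactants: 8 3,6-bis(benzyloxy)-2-iodo-5-methoxyphenol; 14 1,3-bis(benzyloxy)-5-ethynyl-2-methoxybenzene; 15 carbon monoxide
Product: 18 5,8-bis(benzyloxy)-2-[3,5-bis(benzyloxy)-4-methoxyphenyl]-7-methoxy-4H-chromen-4-one, via hydroxyaryl ynone 16 (not isolated), via enaminone 17 (not isolated)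
Conditions: PdCl2(PPh3)2 (5 mol %), CO (5 bar), Et2NH, 80 °C, autoclave, no copper salt
Reagents that add atoms: carbon monoxide 15, [C-]#[O+]
Why: The precatalyst is reduced in the flask to zerovalent palladium, oxidative addition takes place at the C4a–I bond of 8, migratory insertion of CO gives an aroylpalladium iodide, and transfer of the acetylide formed from 14 with Et2NH followed by reductive elimination delivers ynone 16, which makes C4–C4a and C3–C4. Et2NH then adds to the alkyne carbon C2 to give enaminone 17, and the C8a hydroxyl attacks the same carbon and expels the amine, so ring C closes by a 6-endo addition–elimination (6-endo-dig counted on 16, 6-endo-trig on 17) that makes O1–C2. The closest known reaction type is the palladium-catalysed carbonylative coupling of 2-iodophenols with terminal arylacetylenes in secondary amines, that is a carbonylative Sonogashira reaction followed by oxa-Michael cyclisation. Three selectivities are needed: carbonylation before alkynylation, capture of the acyl complex by the alkyne and not by the amine, and flavone closure in preference to aurone closure. The first is secured by leaving out copper, by CO pressure and by the electron-rich arylpalladium flanked by two ortho oxygens, which should insert CO quickly; the second by the same ortho substituents, which screen the aroyl carbon from the bulky amine more than from the slim acetylide; the third by enaminone 17, whose only electrophilic carbon is C2. No stereocentre is formed, and the benzyl and methyl ethers are spectators.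

**Step 12**
Reactants: 18 5,8-bis(benzyloxy)-2-[3,5-bis(benzyloxy)-4-methoxyphenyl]-7-methoxy-4H-chromen-4-one
Product: 20 5,8-bis(benzyloxy)-2-[3,5-bis(benzyloxy)-4-methoxyphenyl]-3-hydroxy-7-methoxy-4H-chromen-4-one, via epoxyflavanone 19 (not isolated)
Conditions: dimethyldioxirane (acetone solution), CH2Cl2, 0 °C to rt; then p-TsOH·H2O (cat.), CH2Cl2, rt
Reagents that add atoms: dimethyldioxirane, CC1(C)OO1
Why: Epoxidation of the enol-ether-like C2=C3 bond of a flavone with dimethyldioxirane, followed by acid-catalysed opening at C2 and loss of H3, is an established flavone-to-flavonol oxidation compatible with benzyl ethers, and the two stereocentres of racemic 19 disappear again on rearomatisation.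

**Step 13**
Reactants: 20 5,8-bis(benzyloxy)-2-[3,5-bis(benzyloxy)-4-methoxyphenyl]-3-hydroxy-7-methoxy-4H-chromen-4-one
Product: 21 2-(3,5-dihydroxy-4-methoxyphenyl)-3,5,8-trihydroxy-7-methoxy-4H-chromen-4-one
Conditions: H2 (1 atm), Pd/C (10 wt % Pd), degassed THF–MeOH, rt; work-up under argon
Reagents that add atoms: none
Why: Catalytic hydrogenolysis removes all four aryl benzyl ethers under neutral conditions, which leaves both methyl ethers and the flavonol double bond intact and avoids the acid-induced 5,7,8 to 5,6,7 ring A isomerisation (Wessely–Moser rearrangement), and exclusion of air protects the 5,8-quinol.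

**Compound list**

| No. | Name | SMILES | Role |
|---|---|---|---|
| 1 | 3,4-dihydroxy-5-methoxybenzaldehyde | COc1cc(C=O)cc(O)c1O | starting material |
| 2 | 4-(benzyloxy)-3-hydroxy-5-methoxybenzaldehyde | COc1cc(C=O)cc(O)c1OCc1ccccc1 | intermediate |
| 3 | 4-(benzyloxy)-3-hydroxy-2-iodo-5-methoxybenzaldehyde | COc1cc(C=O)c(I)c(O)c1OCc1ccccc1 | intermediate |
| 4 | 4-(benzyloxy)-2-iodo-5-methoxy-3-(methoxymethoxy)benzaldehyde | COCOc1c(I)c(C=O)cc(OC)c1OCc1ccccc1 | intermediate |
| 5 | 4-(benzyloxy)-2-iodo-5-methoxy-3-(methoxymethoxy)phenyl formate | COCOc1c(I)c(OC=O)cc(OC)c1OCc1ccccc1 | intermediate |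
| 6 | 4-(benzyloxy)-2-iodo-5-methoxy-3-(methoxymethoxy)phenol | COCOc1c(I)c(O)cc(OC)c1OCc1ccccc1 | intermediate |
| 7 | 1,4-bis(benzyloxy)-2-iodo-5-methoxy-3-(methoxymethoxy)benzene | COCOc1c(I)c(OCc2ccccc2)cc(OC)c1OCc1ccccc1 | intermediate |
| 8 | 3,6-bis(benzyloxy)-2-iodo-5-methoxyphenol | Oc1c(I)c(OCc2ccccc2)cc(OC)c1OCc1ccccc1 | intermediate |
| 9 | 3,5-dihydroxy-4-methoxybenzoic acid | COc1c(O)cc(C(=O)O)cc1O | starting material |
| 10 | benzyl 3,5-bis(benzyloxy)-4-methoxybenzoate | COc1c(OCc2ccccc2)cc(C(=O)OCc2ccccc2)cc1OCc1ccccc1 | intermediate |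
| 11 | [3,5-bis(benzyloxy)-4-methoxyphenyl]methanol | COc1c(OCc2ccccc2)cc(CO)cc1OCc1ccccc1 | intermediate |
| 12 | 3,5-bis(benzyloxy)-4-methoxybenzaldehyde | COc1c(OCc2ccccc2)cc(C=O)cc1OCc1ccccc1 | intermediate |
| 13 | dimethyl (1-diazo-2-oxopropyl)phosphonate | CC(=O)C(=[N+]=[N-])P(=O)(OC)OC | starting material |
| 14 | 1,3-bis(benzyloxy)-5-ethynyl-2-methoxybenzene | C#Cc1cc(OCc2ccccc2)c(OC)c(OCc2ccccc2)c1 | intermediate |
| 15 | carbon monoxide | [C-]#[O+] | starting material |
| 16 | 1-[3,6-bis(benzyloxy)-2-hydroxy-4-methoxyphenyl]-3-[3,5-bis(benzyloxy)-4-methoxyphenyl]prop-2-yn-1-one | COc1cc(OCc2ccccc2)c(C(=O)C#Cc2cc(OCc3ccccc3)c(OC)c(OCc3ccccc3)c2)c(O)c1OCc1ccccc1 | intermediate |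
| 17 | (2E)-1-[3,6-bis(benzyloxy)-2-hydroxy-4-methoxyphenyl]-3-[3,5-bis(benzyloxy)-4-methoxyphenyl]-3-(diethylamino)prop-2-en-1-one | COc1cc(OCc2ccccc2)c(C(=O)/C=C(/N(CC)CC)c2cc(OCc3ccccc3)c(OC)c(OCc3ccccc3)c2)c(O)c1OCc1ccccc1 | intermediate |
| 18 | 5,8-bis(benzyloxy)-2-[3,5-bis(benzyloxy)-4-methoxyphenyl]-7-methoxy-4H-chromen-4-one | COc1cc(OCc2ccccc2)c2c(=O)cc(-c3cc(OCc4ccccc4)c(OC)c(OCc4ccccc4)c3)oc2c1OCc1ccccc1 | intermediate |
| 19 | racemic 2,3-epoxide of 18 (oxirane cis-fused across C2–C3 of the chroman-4-one, aryl group on C2; one enantiomer drawn) | COc1cc(OCc2ccccc2)c2c(c1OCc1ccccc1)O[C@@]1(c3cc(OCc4ccccc4)c(OC)c(OCc4ccccc4)c3)O[C@H]1C2=O | intermediate |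
| 20 | 5,8-bis(benzyloxy)-2-[3,5-bis(benzyloxy)-4-methoxyphenyl]-3-hydroxy-7-methoxy-4H-chromen-4-one | COc1cc(OCc2ccccc2)c2c(=O)c(O)c(-c3cc(OCc4ccccc4)c(OC)c(OCc4ccccc4)c3)oc2c1OCc1ccccc1 | intermediate |
| 21 | 2-(3,5-dihydroxy-4-methoxyphenyl)-3,5,8-trihydroxy-7-methoxy-4H-chromen-4-one | COc1cc(O)c2c(=O)c(O)c(-c3cc(O)c(OC)c(O)c3)oc2c1O | target |

**Totals**

Total step count: 13.
Longest linear sequence: 9 (steps 1 to 6, then 11, 12 and 13).

**The three steps most likely to fail**

**Step 11.** Several things may go wrong with the hindered, electron-rich iodide: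
- alkynylation may outrun CO insertion, followed by closure to a five-membered oxygen ring;
- diethylamine may capture the aroylpalladium complex;
- oxidative addition may be slow under CO.

Fallback: the C4 carbon is brought in on the alkyne partner and joined to ring A by a Grignard acylation, without palladium or CO. The fallback sets out from 14 and 7.
- Alkyne 14 is deprotonated with n-BuLi (THF, −78 °C) to the lithium acetylide F1. This is acylated with N-methoxy-N-methylcarbamoyl chloride to the alkynyl Weinreb amide F2.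
- Iodide 7 undergoes iodine–magnesium exchange with iPrMgCl·LiCl (THF, −20 to 0 °C) to the arylmagnesium chloride F3. This adds to F2 and, after aqueous NH4Cl, gives the MOM-protected ynone F4.
- Catalytic HCl in MeOH–THF frees the phenol, and the route is rejoined at 16, now as an isolated compound. Et2NH in EtOH at rt carries 16 through 17 to 18.

**Step 2.** Site selectivity between C2 and C6 may be poor, or a second iodination may set in before the first is complete.

Fallback: iodine is introduced by directed ortho-metalation in place of electrophilic substitution. The fallback sets out from 2.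
- The free hydroxyl of 2 is carbamoylated (ClC(O)NEt2, K2CO3, MeCN, reflux) to the formyl aryl carbamate F5.
- mCPBA gives the formate carbamate F6, and carbonate-catalysed methanolysis gives the hydroxy carbamate F7.
- BnBr and K2CO3 in DMF give the dibenzyl carbamate F8.
- Lithium 2,2,6,6-tetramethylpiperidide (THF, −78 °C) spares the benzylic CH2 groups and removes the proton between the carbamate and the benzyloxy group, giving the aryllithium F9.
- I2 converts F9 into the iodo carbamate F10.
- Hydrolysis with KOH in aqueous EtOH at reflux rejoins the route at 8.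

**Step 12.** Oxygen transfer to the conjugated C2=C3 bond may be slow, so that oxidation of benzylic C–H bonds or of the oxygen-rich rings competes, and the epoxide may open incompletely.

Fallback: the hydroxyl is installed through an anion instead of an electrophilic oxidant. The fallback sets out from 18.
- Deprotonation of 18 at C3 with LiN(iPr)2 (THF, −78 °C) gives the 3-lithioflavone F11.
- B(OMe)3 followed by AcOH gives the dimethyl flavon-3-ylboronate F12.
- H2O2 (0 °C to rt) oxidises the C–B bond, and the route is rejoined at 20.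

**Further compounds**

F1 | step 11 | lithium [3,5-bis(benzyloxy)-4-methoxyphenyl]acetylide | [Li]C#Cc1cc(OCc2ccccc2)c(OC)c(OCc2ccccc2)c1
F2 | step 11 | 3-[3,5-bis(benzyloxy)-4-methoxyphenyl]-N-methoxy-N-methylprop-2-ynamide | CON(C)C(=O)C#Cc1cc(OCc2ccccc2)c(OC)c(OCc2ccccc2)c1
F3 | step 11 | [3,6-bis(benzyloxy)-4-methoxy-2-(methoxymethoxy)phenyl]magnesium chloride | COCOc1c([Mg]Cl)c(OCc2ccccc2)cc(OC)c1OCc1ccccc1
F4 | step 11 | 1-[3,6-bis(benzyloxy)-4-methoxy-2-(methoxymethoxy)phenyl]-3-[3,5-bis(benzyloxy)-4-methoxyphenyl]prop-2-yn-1-one | COCOc1c(C(=O)C#Cc2cc(OCc3ccccc3)c(OC)c(OCc3ccccc3)c2)c(OCc2ccccc2)cc(OC)c1OCc1ccccc1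
F5 | step 2 | 2-(benzyloxy)-5-formyl-3-methoxyphenyl diethylcarbamate | CCN(CC)C(=O)Oc1cc(C=O)cc(OC)c1OCc1ccccc1
F6 | step 2 | 2-(benzyloxy)-5-(formyloxy)-3-methoxyphenyl diethylcarbamate | CCN(CC)C(=O)Oc1cc(OC=O)cc(OC)c1OCc1ccccc1
F7 | step 2 | 2-(benzyloxy)-5-hydroxy-3-methoxyphenyl diethylcarbamate | CCN(CC)C(=O)Oc1cc(O)cc(OC)c1OCc1ccccc1
F8 | step 2 | 2,5-bis(benzyloxy)-3-methoxyphenyl diethylcarbamate | CCN(CC)C(=O)Oc1cc(OCc2ccccc2)cc(OC)c1OCc1ccccc1
F9 | step 2 | [3,6-bis(benzyloxy)-2-(diethylcarbamoyloxy)-4-methoxyphenyl]lithium | CCN(CC)C(=O)Oc1c([Li])c(OCc2ccccc2)cc(OC)c1OCc1ccccc1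
F10 | step 2 | 3,6-bis(benzyloxy)-2-iodo-5-methoxyphenyl diethylcarbamate | CCN(CC)C(=O)Oc1c(I)c(OCc2ccccc2)cc(OC)c1OCc1ccccc1
F11 | step 12 | {5,8-bis(benzyloxy)-2-[3,5-bis(benzyloxy)-4-methoxyphenyl]-7-methoxy-4-oxo-4H-chromen-3-yl}lithium | COc1cc(OCc2ccccc2)c2c(=O)c([Li])c(-c3cc(OCc4ccccc4)c(OC)c(OCc4ccccc4)c3)oc2c1OCc1ccccc1
F12 | step 12 | dimethyl {5,8-bis(benzyloxy)-2-[3,5-bis(benzyloxy)-4-methoxyphenyl]-7-methoxy-4-oxo-4H-chromen-3-yl}boronate | COB(OC)c1c(-c2cc(OCc3ccccc3)c(OC)c(OCc3ccccc3)c2)oc2c(OCc3ccccc3)c(OC)cc(OCc3ccccc3)c2c1=O
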